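## Structural features

The target has three rings joined through one spiro carbon and one fused bond. Ring A is an enolised 2-acylcyclohexane-1,3,5-trione with an isovaleryl group on the carbon between two oxygenated carbons and two prenyl groups on a second carbon. Its remaining saturated carbon is the spiro centre shared with cyclohexane ring B, which is trans-fused to cyclopentane ring C.

There are five stereocentres: the spiro carbon, the two adjacent ring-fusion CH carbons, and two tertiary methyl carbinols. One carbinol is in ring C, next to the fusion carbon that bears the ring-B CH2. The other is in ring B, next to the other fusion carbon and separated from the spiro carbon by a CH2.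

The spiro carbon is stereogenic only because its two ring-A carbonyl neighbours differ: one is flanked by the diprenyl carbon, the other by the acyl-bearing carbon. The former is cis and 1,3-diaxial to the ring-B hydroxyl, so a lactone can tell the two apart.

Fragile features are the ketone between two quaternary carbons in a β-dicarbonyl array (retro-Claisen cleavage, also by the neighbouring hydroxyl), the two tertiary alcohols (elimination), the prenyl alkenes (acid-induced addition of the enol oxygen) and the ambident enolised triketone.

The real difficulty is the congested spiro centre, whose sense must be tied to the distant hydrindane centres, together with two carbinols that cannot be corrected by epimerisation.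

The key step uses ring C. The two ring-fusion carbons are vicinal with trans substituents and the next ring atom is a carbinol carbon, so ring C is a masked 2,3-trans-disubstituted cyclopentanone. Its β-substituent (a three-carbon unit ending in the ring-B carbinol carbon) and its α-substituent (the ring-B CH2 bound to the spiro carbon) can be attached to cyclopentenone in one conjugate-addition/enolate-trapping event. Mapping 7 onto 18 confirms that its (R) α-carbon and (S) β-carbon are the two ring-fusion centres, so no structure needed correction.

## Logic of the disconnections

18 ⇒ 15 + 16 (twice). The two bonds from the ring-A carbon between the ketone and the enol carbon to the prenyl CH2 groups are cut. This carbon is the only ring-A position of 15 that still bears hydrogen, and the two groups are identical, so no stereocentre is at stake. Ten carbons are removed and the last step needs no protecting group. The forward step must alkylate at carbon twice (through 17) without cleaving the ketone that becomes non-enolisable.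

15 ⇒ 13. The bond between the acyl-bearing ring carbon and the carbonyl carbon on the spiro centre that is trans to the ring-B hydroxyl is cut (Claisen retron). Ring A opens to a triketo ester chain and the spiro carbon becomes an ordinary quaternary carbon with one ester and one acyl group. The forward step must be a C-acylation by the doubly activated CH2; the silyl ether still present at that point (14) is removed in the same flask.

13 ⇒ 10 + 11. The bond between the chain ketone on the future spiro carbon and its neighbouring CH2 is cut. In 10 that carbonyl is held as a lactone by the ring-B oxygen, which distinguishes it from the methyl ester on the same carbon and decides the spiro configuration. All ring-A carbons not derived from the malonate, and the whole isovaleryl group, come from one commercial diketone. The forward step needs a terminal carbanion (12) that attacks the lactone and not the ester.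

10 ⇒ 9. The bond from the malonate carbon to the ring-B CH2 next to the carbinol carbon, and the lactone C–O bond at that carbinol carbon, are cut (malonyl radical plus 1,1-disubstituted alkene). Ring B and two stereocentres disappear, leaving a monocyclic cyclopentane. The forward step must close 6-endo, oxidise the tertiary radical and let the ester capture the cation.

9 ⇒ 8 ⇒ 7. The silyl group is removed and the C–CH3 bond of the ring-C carbinol is cut to reveal the ketone. The forward addition must deliver methyl anti to the neighbouring branch with a reagent that ignores the esters and the acidic malonate hydrogen. The silyl ether is added because the new hydroxyl lies cis to the malonate branch and could otherwise lactonise.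

7 ⇒ 5 + 2 + 4. The bond from the β-carbon to the isopropenyl carbon and the bond from the α-carbon to the CH2 are cut. The whole carbon set of rings B and C, apart from the carbinol methyl, is reduced to three small pieces. The forward step must control the absolute configuration at the β-carbon and the trans relationship. The precursor set is tuned in two ways: 2 is prepared in a weakly coordinating ether, and 4 is freshly cracked and added only after 2 is consumed.

2 ⇒ 1 and 4 ⇒ 3. The C–Mg bond and the C=CH2 bond are cut, leading to the alkenyl bromide and to the malonate plus formaldehyde.

## Other disconnections considered

Alternative 1: The cut is the bond between the spiro carbon and the ring-A carbonyl carbon flanked by the diprenyl carbon. In the forward sense the spiro epoxide A2 joins a 2,2-diprenylcyclopentane-1,3-dione to the ring-B carbon through an epoxide. BF3·OEt2 opens it at the tertiary ring-B carbon, the acyl carbon migrates to that centre with inversion, and the oxygen left behind becomes the second carbonyl. The five-membered dione grows into ring A and gives A1.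

- In favour: the 1,2-acyl shift of an α,β-epoxy ketone is stereospecific, so the spiro centre is copied from the epoxide. The prenyl groups are installed on a simple dione, so the congested late gem-diprenylation of step 9 is avoided; on this point the alternative is better than the chosen plan. The acyl/diprenyl orientation is unambiguous, which equals what 10 achieves.
- Against: the epoxide configuration must first be set by face-selective epoxidation of a hindered, electron-poor tetrasubstituted alkene. BF3 meets two tertiary silyl ethers, two prenyl alkenes and a developing tertiary cation, so elimination, hydride shift or alkyl migration can compete. A1 still needs C-acylation and desilylation.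
- Comparison: both plans derive the spiro configuration from a hydrindane centre. The chosen plan uses a chair-locked lactonisation that can give only one isomer, whereas the alternative depends on a facial selectivity that is not obvious in advance. The alternative replaces only steps 6–9 and needs more operations for that stretch (ring-B ketone, alkylidene formation, epoxidation, rearrangement, acylation, desilylation).

Alternative 2: The cuts are the spiro-carbon-to-CH2 bond and the bond between the two ring-fusion carbons. Triene A4 would come from (S)-linalool A5 by allylic oxidation and Knoevenagel condensation with 3. On heating it would undergo intramolecular Diels–Alder reaction, with the alkylidene-malonate alkene plus the trisubstituted alkene as diene and the carbinol vinyl group as dienophile, closing rings B and C together to give A3.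

- In favour: two rings, two C–C bonds and both ring-fusion centres form in one step from a terpene alcohol that already holds the ring-C carbinol. No organometallic reagent or chiral catalyst is needed. The gem-diester and ring-B alkene of A3 are ready for an acid-mediated lactonisation equivalent to step 6. In ring and bond economy this is better than the chosen plan.
- Against: a diene made electron-poor by two esters is mismatched with an unactivated vinyl group, so high temperature is needed. That puts the tertiary allylic alcohol (dehydration) and the dienyl malonate (1,5-hydrogen shift) at risk. A three-atom tether gives little inherent preference between trans and cis fusion. The only control element is a carbinol whose methyl and hydroxyl differ little in size, so facial selectivity is uncertain. The less common (S) antipode of the terpene is required.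
- Comparison: the chosen plan sets the fusion centres by a ligand and a thermodynamic trans preference that do not depend on the carbinol, and then sets the carbinol by substrate control. It is longer by a few steps but each stereocentre has its own control element. The alternative is equal in how it later reaches the lactone.

Alternative 3: The cut is the bond between the ring-C carbinol carbon and the ring-fusion carbon that bears the one-carbon branch; ring C is seen as a contracted cyclohexanone. Diazo ketone A7 would come from (S)-limonene A8 by 1,2-oxygenation, oxidation to the hydroxy ketone, silylation and diazo transfer. Photolysis in MeOH triggers Wolff rearrangement with migration of the silyloxy-bearing carbon, and the ketene is trapped as ester A6.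

- In favour: the absolute configuration comes from the chiral pool, which is better than relying on the enantioselectivity of a catalyst. The migrating carbon keeps its configuration, so the carbinol is set on a six-membered ring where epoxide or diol chemistry is predictable; this is equal to or better than step 4. The trans relationship follows from equilibration of the ester, equal to the chosen plan.
- Against: A6 carries only a one-carbon branch at the ester level, so reduction, activation and malonate alkylation are needed to reach the stage of 9. The diazo ketone itself takes about five steps. The carbene can also insert into the O–H of MeOH, undergo 1,2-hydrogen shift or add to the isopropenyl alkene. Photochemistry limits scale, and the less abundant limonene antipode is needed.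
- Comparison: structurally it delivers the same ring-C pattern as 7. Mechanistically it is stereospecific where the chosen step is catalyst-controlled. In step count it is clearly longer, since step 3 attaches the malonate and the isopropenyl group in one operation.

Key step: step 3

Assumption: the sense of induction of the ferrocenyl diphosphine is assigned in a pilot run and the antipode that gives 7 is used (both are commercial); enolised triones are drawn as one tautomer.

## Route

Step 1
Reactants: 1 2-bromopropene
Product: 2 isopropenylmagnesium bromide
Conditions: Mg turnings, BrCH2CH2Br (cat.), 2-MeTHF, 40–45 °C
Reagents that add atoms: magnesium, [Mg]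
Why: Insertion of magnesium into the alkenyl C–Br bond (Grignard formation); 2-methyltetrahydrofuran replaces THF because the copper–diphosphine step that follows loses selectivity in strongly coordinating solvent.

Step 2
Reactants: 3 dimethyl malonate
Product: 4 dimethyl methylidenemalonate
Conditions: (CH2O)n, Cu(OAc)2·H2O (cat.), KOAc (cat.), AcOH, 100 °C; then vacuum distillation, used at once
Reagents that add atoms: paraformaldehyde (as formaldehyde), C=O
Why: Knoevenagel condensation with formaldehyde and loss of water gives the doubly activated alkene; distillation cracks oligomers, and the monomer is used fresh because traces of base polymerise it.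

Step 3
Reactants: 5 cyclopent-2-en-1-one; 2 isopropenylmagnesium bromide; 4 dimethyl methylidenemalonate
Product: 7 dimethyl 2-{[(1R,2S)-5-oxo-2-(prop-1-en-2-yl)cyclopentyl]methyl}propanedioate, via bromomagnesium enolate 6 (not isolated)
Conditions: CuBr·SMe2 (5 mol%), 1-[2-(diphenylphosphino)ferrocenyl]ethyldicyclohexylphosphine (Josiphos, 6 mol%; the antipode that gives 7), t-BuOMe, −78 °C, slow addition of 2 (1.0 equiv) to 5 (1.05 equiv); then 4 (1.2 equiv), −78 → −40 °C; cold 1 M HCl
Reagents that add atoms: none
Why: Transmetallation of 2 to the CuBr·SMe2–diphosphine complex gives an alkenyl species of monovalent copper that binds the enone as a π-complex, adds oxidatively at the β-carbon to a trivalent copper intermediate and reductively eliminates, leaving the regiodefined bromomagnesium enolate 6. Enolate 6 then adds through its α-carbon to the very electrophilic alkene 4 (Michael addition), and the resulting malonate anion is too stabilised to add to a second molecule of 4 at low temperature. The closest known reaction type is the copper/ferrocenyl-diphosphine-catalysed asymmetric conjugate addition of Grignard reagents to cyclic enones with trapping of the magnesium enolate by an electrophile in the same flask. No ring is closed. The configuration at the isopropenyl-bearing carbon is set by the chiral diphosphine on copper, which selects the enone face. The configuration at the α-carbon follows from approach of 4 anti to the new isopropenyl group and is backed by the thermodynamic preference for trans at this epimerisable position. The step needs 1,4- over 1,2-addition, secured by slow addition of 2 to the catalyst at −78 °C in weakly coordinating solvent, and a single trapping without enolate equilibration, secured by the absence of a proton source, by consuming 2 fully (slight excess of 5) before 4 is added and by keeping 4 near one equivalent.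

Step 4
Reactants: 7 dimethyl 2-{[(1R,2S)-5-oxo-2-(prop-1-en-2-yl)cyclopentyl]methyl}propanedioate
Product: 8 dimethyl 2-{[(1R,2S,5S)-2-hydroxy-2-methyl-5-(prop-1-en-2-yl)cyclopentyl]methyl}propanedioate
Conditions: MeTi(OiPr)3 (2.5 equiv, 1 M in THF), Et2O, −40 → 0 °C; cold dilute HCl
Reagents that add atoms: methyltitanium triisopropoxide, C[Ti](OC(C)C)(OC(C)C)OC(C)C
Why: MeTi(OiPr)3 is a non-basic, ketone-selective methyl donor that leaves the esters and the acidic malonate C–H alone (titanium-mediated 1,2-addition); the bulky reagent approaches anti to the adjacent CH2CH(CO2Me)2 branch, so the hydroxyl ends up cis to that branch and the carbinol is (S). Low temperature and a cold quench keep the tertiary titanium alkoxide from lactonising onto the malonate.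

Step 5
Reactants: 8 dimethyl 2-{[(1R,2S,5S)-2-hydroxy-2-methyl-5-(prop-1-en-2-yl)cyclopentyl]methyl}propanedioate
Product: 9 dimethyl 2-{[(1R,2S,5S)-2-methyl-5-(prop-1-en-2-yl)-2-[(triethylsilyl)oxy]cyclopentyl]methyl}propanedioate
Conditions: TESOTf (1.5 equiv), 2,6-lutidine (3 equiv), CH2Cl2, −78 → 0 °C
Reagents that add atoms: triethylsilyl trifluoromethanesulfonate, CC[Si](CC)(CC)OS(=O)(=O)C(F)(F)F
Why: A silyl triflate with a hindered pyridine base silylates tertiary alcohols rapidly (silyl ether formation); capping the hydroxyl that sits cis to the malonate branch removes the risk of δ-lactone formation in the hot acidic oxidation that follows.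

Step 6
Reactants: 9 dimethyl 2-{[(1R,2S,5S)-2-methyl-5-(prop-1-en-2-yl)-2-[(triethylsilyl)oxy]cyclopentyl]methyl}propanedioate
Product: 10 tricyclic lactone methyl ester (trans-fused hydrindane, γ-lactone between the ring-B carbinol oxygen and the axial carboxyl on the future spiro carbon, equatorial CO2Me, ring-C OTES)
Conditions: Mn(OAc)3·2H2O (2.5 equiv), KOAc (2 equiv), degassed AcOH, 65 °C
Reagents that add atoms: none
Why: Mn(OAc)3 oxidises the malonate through its manganese enolate to an electrophilic malonyl radical, which closes ring B by 6-endo-trig attack on the CH2 terminus of the 1,1-disubstituted alkene (the 5-exo mode would need a trans-fused bicyclo[3.3.0]octane); a second equivalent of trivalent manganese oxidises the tertiary radical to a cation that the axial ester carbonyl captures with loss of its methyl group as methyl acetate (manganese triacetate oxidative radical cyclisation with lactonising termination). Ring B is a chair locked by the trans fusion, so only the axial ester can reach the cation and only from the axial face; this fixes the ring-B carbinol centre (oxygen axial, methyl equatorial, R) and the spiro carbon (lactone carbonyl cis to that oxygen).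

Step 7
Reactants: 10 tricyclic lactone methyl ester; 11 6-methylheptane-2,4-dione
Product: 13 hydroxy triketo ester (methyl ester with an axial 7-methyl-3,5-dioxooctanoyl group on the same ring-B carbon), via dilithio dianion 12 (not isolated)
Conditions: 11 (3 equiv), LDA (6 equiv), THF, 0 °C; then 10, −78 → 0 °C; cold 1 M HCl to pH 4
Reagents that add atoms: none
Why: Two equivalents of LDA convert 11 into its 1,3-dianion, whose terminal carbanion acylates esters at carbon (acylation of a β-diketone dianion to a 1,3,5-triketone, a crossed Claisen condensation); the strained bridged lactone, which cannot adopt the stabilised Z-ester geometry, is the better acyl donor than the methyl ester on the same carbon, and the new triketone is deprotonated at once, which stops a second addition. No stereocentre is formed; the lactone/ester distinction from step 6 places the future diprenyl carbon next to the carbonyl that is cis to the ring-B hydroxyl.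

Step 8
Reactants: 13 hydroxy triketo ester
Product: 15 spiro acyl trione diol (target lacking both prenyl groups), via spiro acyl trione silyl ether 14 (not isolated)
Conditions: NaOMe (5 equiv), MeOH, 60 °C; then 2 M aq. HCl to pH 1, 23 °C
Reagents that add atoms: none
Why: Under equilibrating methoxide the doubly activated CH2 between the two outer ketones attacks the methyl ester in a 6-exo-trig Claisen (Dieckmann-type) cyclisation, the known fate of 3,5,7-triketo esters, and the product leaves the equilibrium as its vinylogous-acid anion; the quaternary spiro carbon blocks the competing aldol mode. Acidification with dilute HCl in the same flask cleaves the tertiary silyl ether, and no stereocentre is touched.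

Step 9
Reactants: 15 spiro acyl trione diol; 16 prenyl bromide (1-bromo-3-methylbut-2-ene)
Product: 18 CNP0198642.4 (target), via monoprenyl trione 17 (not isolated)
Conditions: 16 (3 equiv), NaOMe (3.5 equiv), MeOH, 0 → 23 °C; 1 M HCl work-up
Reagents that add atoms: none
Why: The dianion of the enolised acyl trione is alkylated at carbon at the only ring-A position that still bears hydrogen, twice in succession, as in the base-mediated gem-diprenylation of acylphloroglucinol-type triones; protic solvent favours C- over O-alkylation and the tertiary hydroxyls are not alkylated. The carbon receives two identical groups, so no stereocentre arises, and ring A stays anionic until work-up, which shields the new non-enolisable ketone from retro-Claisen cleavage.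

## Compound list

1 | 2-bromopropene | CC(Br)=C | starting material
2 | isopropenylmagnesium bromide | CC(=C)[Mg]Br | intermediate
3 | dimethyl malonate | COC(=O)CC(=O)OC | starting material
4 | dimethyl methylidenemalonate | C=C(C(=O)OC)C(=O)OC | intermediate
5 | cyclopent-2-en-1-one | O=C1C=CCC1 | starting material
6 | bromomagnesium (S)-3-(prop-1-en-2-yl)cyclopent-1-en-1-olate | CC(=C)[C@H]1CCC(O[Mg]Br)=C1 | intermediate
7 | dimethyl 2-{[(1R,2S)-5-oxo-2-(prop-1-en-2-yl)cyclopentyl]methyl}propanedioate (trans) | COC(=O)C(C[C@@H]1[C@H](CCC1=O)C(C)=C)C(=O)OC | intermediate
8 | dimethyl 2-{[(1R,2S,5S)-2-hydroxy-2-methyl-5-(prop-1-en-2-yl)cyclopentyl]methyl}propanedioate (OH cis to the malonylmethyl branch) | COC(=O)C(C[C@@H]1[C@H](CC[C@]1(C)O)C(C)=C)C(=O)OC | intermediate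
9 | dimethyl 2-{[(1R,2S,5S)-2-methyl-5-(prop-1-en-2-yl)-2-[(triethylsilyl)oxy]cyclopentyl]methyl}propanedioate | COC(=O)C(C[C@@H]1[C@H](CC[C@]1(C)O[Si](CC)(CC)CC)C(C)=C)C(=O)OC | intermediate
10 | tricyclic lactone methyl ester: trans-fused octahydroindene (1S,3aS,4R,7aR; C1 = ring-C carbinol with OTES, C4 = ring-B carbinol, C6 = future spiro carbon) with the C4 oxygen and the axial C6 carboxyl joined as a γ-lactone and an equatorial CO2Me on C6 | O=C1[C@@]2(C[C@@H]3[C@H](CC[C@]3(C)O[Si](CC)(CC)CC)[C@](C)(O1)C2)C(=O)OC | intermediate
11 | 6-methylheptane-2,4-dione | CC(=O)CC(=O)CC(C)C | starting material
12 | dilithio 1,3-dianion of 6-methylheptane-2,4-dione (bis-enolate form) | C=C(O[Li])C=C(O[Li])CC(C)C | intermediate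
13 | hydroxy triketo ester: the same octahydroindene with free axial OH on C4, OTES on C1, and on C6 an equatorial CO2Me and an axial 7-methyl-3,5-dioxooctanoyl group | CC(C)CC(=O)CC(=O)CC(=O)[C@@]1(C[C@@H]2[C@H](CC[C@]2(C)O[Si](CC)(CC)CC)[C@](C)(O)C1)C(=O)OC | intermediate
14 | spiro acyl trione silyl ether: ring A closed (isovaleryl on the carbon between enol carbon and ketone, CH2 between the other ketone and the enol carbon), ring-C OTES, ring-B OH free | C1C(=O)[C@@]2(C[C@@H]3[C@H](CC[C@]3(C)O[Si](CC)(CC)CC)[C@](C)(O)C2)C(=O)C(C(=O)CC(C)C)=C1O | intermediate
15 | spiro acyl trione diol: the target lacking both prenyl groups | C1C(=O)[C@@]2(C[C@@H]3[C@H](CC[C@]3(C)O)[C@](C)(O)C2)C(=O)C(C(=O)CC(C)C)=C1O | intermediate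
16 | prenyl bromide (1-bromo-3-methylbut-2-ene) | CC(C)=CCBr | starting material
17 | monoprenyl trione: the target lacking one prenyl group, drawn as the dienol | CC(C)=CCC1=C(O)[C@@]2(C[C@@H]3[C@H](CC[C@]3(C)O)[C@](C)(O)C2)C(=O)C(C(=O)CC(C)C)=C1O | intermediate
18 | CNP0198642.4: spiro compound of 2-isovaleryl-4,4-diprenyl-enolised cyclohexanetrione (ring A) and the (1S,3aS,4R,7aR)-1,4-dihydroxy-1,4-dimethyl-octahydroindene (rings C and B), spiro carbon C6 with the diprenyl-flanked carbonyl cis to the C4 hydroxyl | CC(C)=CCC1(CC=C(C)C)C(=O)[C@@]2(C[C@@H]3[C@H](CC[C@]3(C)O)[C@](C)(O)C2)C(=O)C(C(=O)CC(C)C)=C1O | target

## Step count and least certain steps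

Total: 9 steps. Longest linear sequence: 8 steps (step 1 or step 2, then steps 3–9).

**Step 3 (key step).** Enantiofacial control may erode, because alkenyl Grignard reagents can add through ligand-free copper species and cyclopentenone is a small, weakly differentiated acceptor. The acceptor 4 may also oligomerise anionically before or after the trapping.

- Fallback: the two bond formations are separated, setting out from 5 and 2 and returning at 7.
- The same copper-catalysed addition is quenched with Me3SiCl/Et3N to give the isolated silyl enol ether (S)-trimethyl{[3-(prop-1-en-2-yl)cyclopent-1-en-1-yl]oxy}silane F1.
- F1 is then joined to 4 in a Lewis-acid-mediated Mukaiyama–Michael reaction (TiCl4, CH2Cl2, −78 °C, aqueous work-up).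
- No anionic chain carrier for polymerisation is present in that step, and the asymmetric step can be tuned for selectivity alone.

**Step 7.** The dianion may attack the methyl ester in competition with the lactone, or fail to add, because both carbonyls sit on the same quaternary carbon and differ only in strain and geometry.

- Fallback: the lactone is first singled out by reduction level, setting out from 10 and returning at 13.
- i-Bu2AlH (toluene, −78 °C) should reduce the lactone, not the hindered methyl ester, to the lactol F2.
- Dianion 12 adds to the aldehyde form of F2 in an aldol addition to give the β-hydroxy diketone F3.
- Dess–Martin periodinane oxidises the secondary alcohol of F3 to 13.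

**Step 6.** The tertiary radical or cation may end by elimination to ring-B alkenes or acetate capture and not by lactonisation. Premature loss of the silyl ether in hot acetic acid would reopen the δ-lactone pathway.

- Fallback: iodine-atom transfer under neutral conditions, setting out from 9 and returning at 10.
- NaH followed by N-iodosuccinimide gives the iodomalonate F4.
- Bu3SnSnBu3 (cat.), hν, benzene, 80 °C effects 6-endo atom-transfer cyclisation to a tertiary iodide, which ionises on heating and is captured by the axial ester with loss of iodomethane.

**Step 9.** O-alkylation and incomplete second alkylation may compete at the congested carbon. The free ring-B hydroxyl may add to the new ketone and open ring A by retro-Claisen cleavage if the medium becomes strongly basic.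

- Fallback: setting out from 15 and returning at 18.
- Pd(PPh3)4 (zerovalent palladium) with allyl methyl carbonate in THF should give double C-allylation, since O-allyl products re-enter the π-allyl manifold, forming the diallyl trione F5.
- Cross-metathesis of F5 with 2-methylbut-2-ene using the second-generation Grubbs catalyst RuCl2(=CHPh)(PCy3)(H2IMes) converts both allyl groups into prenyl groups.

**Step 4.** The tertiary titanium alkoxide, cis to the malonate branch, may undergo transesterification to a δ-lactone, and facial selectivity may be incomplete because the β-isopropenyl group lies on the face that the reagent must use.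

- Fallback: setting out from 7 and returning at 8.
- NaH (1.0 equiv, THF, 0 °C) converts the malonate into its sodium enolate F6, which switches off both ester carbonyls as acyl donors.
- The organocerium reagent from MeMgBr and CeCl3 is then added at −78 °C and the mixture is quenched cold with AcOH.

## Further compounds

F1 | step 3 | (S)-trimethyl{[3-(prop-1-en-2-yl)cyclopent-1-en-1-yl]oxy}silane | C[Si](C)(C)OC1=C[C@H](CC1)C(C)=C
F2 | step 7 | lactol of 10 (lactone carbonyl reduced to the hemiacetal, mixture at the hemiacetal carbon) | OC1[C@@]2(C[C@@H]3[C@H](CC[C@]3(C)O[Si](CC)(CC)CC)[C@](C)(O1)C2)C(=O)OC
F3 | step 7 | β-hydroxy diketone: 13 with the chain ketone next to the ring carbon as a secondary alcohol (mixture at that carbon) | CC(C)CC(=O)CC(=O)CC(O)[C@@]1(C[C@@H]2[C@H](CC[C@]2(C)O[Si](CC)(CC)CC)[C@](C)(O)C1)C(=O)OC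
F4 | step 6 | dimethyl 2-iodo-2-{[(1R,2S,5S)-2-methyl-5-(prop-1-en-2-yl)-2-[(triethylsilyl)oxy]cyclopentyl]methyl}propanedioate | COC(=O)C(I)(C[C@@H]1[C@H](CC[C@]1(C)O[Si](CC)(CC)CC)C(C)=C)C(=O)OC
F5 | step 9 | diallyl analogue of the target (two allyl groups in place of the two prenyl groups) | C=CCC1(CC=C)C(=O)[C@@]2(C[C@@H]3[C@H](CC[C@]3(C)O)[C@](C)(O)C2)C(=O)C(C(=O)CC(C)C)=C1O
F6 | step 4 | sodium malonate enolate of 7 | COC(=O)C(C[C@@H]1[C@H](CCC1=O)C(C)=C)=C(OC)O[Na]
A1 | alternative 1 | target lacking the isovaleryl group, bis(triethylsilyl) ether | CC(C)=CCC1(CC=C(C)C)C(=O)[C@@]2(C[C@@H]3[C@H](CC[C@]3(C)O[Si](CC)(CC)CC)[C@](C)(O[Si](CC)(CC)CC)C2)C(=O)CC1=O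
A2 | alternative 1 | spiro epoxide joining C4 of 2,2-diprenylcyclopentane-1,3-dione to the ring-B carbon of the bis(triethylsilyl)-protected hydrindane (epoxide oxygen on the ring-B face opposite the future diprenyl-flanked carbonyl; one epimer at the dione carbon drawn) | CC(C)=CCC1(CC=C(C)C)C(=O)C[C@]4(C1=O)[C@@]2(C[C@@H]3[C@H](CC[C@]3(C)O[Si](CC)(CC)CC)[C@](C)(O[Si](CC)(CC)CC)C2)O4
A3 | alternative 2 | trans-fused hydrindene gem-diester with ring-B trisubstituted alkene and ring-C methyl carbinol | COC(=O)C1(C(=O)OC)C[C@@H]2[C@H](CC[C@]2(C)O)C(C)=C1
A4 | alternative 2 | dimethyl 2-[(2E,6S)-6-hydroxy-2,6-dimethylocta-2,7-dien-1-ylidene]propanedioate | COC(=O)C(C(=O)OC)=C/C(C)=C/CC[C@](C=C)(C)O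
A5 | alternative 2 | (S)-linalool | CC(C)=CCC[C@](C=C)(C)O
A6 | alternative 3 | methyl (1R,2S,5S)-5-methyl-2-(prop-1-en-2-yl)-5-[(triethylsilyl)oxy]cyclopentane-1-carboxylate | COC(=O)[C@@H]1[C@H](CC[C@]1(C)O[Si](CC)(CC)CC)C(C)=C
A7 | alternative 3 | (3R,6S)-2-diazo-6-methyl-3-(prop-1-en-2-yl)-6-[(triethylsilyl)oxy]cyclohexan-1-one | CC(=C)[C@H]1CC[C@](C)(O[Si](CC)(CC)CC)C(=O)C1=[N+]=[N-]
A8 | alternative 3 | (S)-limonene | CC1=CC[C@H](CC1)C(C)=C
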